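(All runs are calculated for substances that don't exist, noise included.)

The time of reading parts these flasks: midnight stands 3.0 h on 20 mM of substrate, dawn 1.0 h on 40 mM, both at 40 °C.

| flask | substrate | coupling partner | free catalyst | second catalyst | temperature | remark | time |
|---|---|---|---|---|---|---|---|
| ochre | 17 mM | 18 mM | 44 µM | 42 µM | 25 °C | run made earlier |  |
| grey | 32 mM | 18 mM | 44 µM | 42 µM | 40 °C | run made earlier |  |
| midnight | 20 mM | 18.0 mM | 44 µM | 42 µM | 40 °C |  | 3.0 h |
| dawn | 40 mM | 18.0 mM | 44 µM | 42 µM | 40 °C |  | 1.0 h |

ochre run (percent of the substrate charged)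

| time / h | intermediate / % | target / % |
|---|---|---|
| 0.167 | 1.0 | 1.0 |
| 0.500 | 3.9 | 1.1 |
| 0.833 | 6.3 | 5.3 |
| 1.33 | 6.7 | 8.0 |
| 2.00 | 7.9 | 13.7 |
| 3.00 | 10.0 | 20.9 |

grey run (percent of the substrate charged)

| time / min | intermediate / % | target / % |
|---|---|---|
| 12.0 | 3.8 | 1.0 |
| 25.0 | 5.7 | 3.8 |
| 40.0 | 7.0 | 7.1 |
| 50.0 | 7.6 | 9.3 |
| 60.0 | 8.8 | 12.9 |
| 80.0 | 11.4 | 16.8 |
| 90.0 | 11.7 | 17.8 |

(scatter of a reading: 0.5 percentage points)

- the winner by amount of intermediate, in percent of the substrate charged; "neither" if no more than 2 percentage points parts them (midnight / dawn / neither)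
- how much intermediate is there at the end, in percent of the substrate charged: midnight
- how much intermediate is there at the end, in percent of the substrate charged: dawn

- what was read earlier has a scatter of 0.5 percentage points, one standard deviation

Intermediate plus target counts what has passed out of the substrate. Grey's last reading gives k = 0.233 h⁻¹, where k, the passage constant, is the logarithm of substrate charged over substrate not yet passed, per hour: a pseudo-first-order constant. The same grey run passes a mean 6.29 mM h⁻¹.

Two extreme flasks can be solved at once, and each gives the share passed: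

constant k: midnight 50.3 %, dawn 20.8 %

constant mM per hour: midnight 94.3 %, dawn 15.7 %

Grey's reading at 40.0 min gives k = 0.228 h⁻¹, about the same. This reckoning therefore sits near the constant-k end, though grey has passed just 29.5 %, so the other end is not excluded.

Intermediate's share of what has passed reads 0.397 at grey's last reading and 0.406 at 60.0 min. Grey stops at 90.0 min, earlier than midnight's 3.0 h, so the midnight figure is the looser of these two estimates of intermediate, each a share carried over unchanged onto the constant-k conversion:

midnight 20.0 %, dawn 8.44 %

The forecast starts elsewhere: “So the first step looks near zero-order, with saturated catalyst.” It names midnight, with midnight at 19 % (10 % to 28 %) and dawn at 7.5 % (6 % to 10 %).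

The flasks give 16.7 % for midnight and 9.37 % for dawn, so midnight holds more. Substrate conversion stands at 51.6 % in midnight and 21.5 % in dawn, beside the 50.3 % and 20.8 % reckoned from k.

    substrate + free catalyst → free catalyst + intermediate (k = 5500 L mol⁻¹ h⁻¹, Ea = 36.0 kJ mol⁻¹)
    2 coupling partner → homo dimer (k = 20.0 L mol⁻¹ h⁻¹, Ea = 56.0 kJ mol⁻¹)
    target → over-reaction product (k = 1.70 × 10⁻⁴ h⁻¹, Ea = 121 kJ mol⁻¹)
    coupling partner + second catalyst + intermediate → second catalyst + target (k = 4.70 × 10⁶ L² mol⁻² h⁻¹, Ea = 37.0 kJ mol⁻¹)
    (constants at 40 °C)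

Midnight is not at rest at 3.0 h: substrate stands at 48.4 % and coupling partner at 12.2 % of its charge. Carried forward, k leaves 0.0921 % of midnight's substrate at 30.0 h, and the flask holds 0.0703 %. In dawn at 10.0 h, k leaves 9.73 % of the substrate, and the flask holds 8.89 %. By 30.0 h midnight's coupling partner stands at 0 %, its target at 45.1 % and its intermediate at 54.7 %, while dawn's intermediate reaches 63.5 % at 10.0 h.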